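Autumn, dawn and dusk received equal amounts and differed in how those amounts went in.

    starting material + partner ⇌ target (K1 = 1.2 M⁻¹, k1 = 0.15 M⁻¹ h⁻¹)
    starting material + 2 partner → side product (k2 = 0.15 M⁻² h⁻¹)
    partner + target ⇌ idle adduct, settled at all times (K3 = 2.1 M⁻¹)

| setting | autumn | dawn | dusk |
|---|---|---|---|
| starting material | 0.25 M (fed, over 30 h) | 0.25 M | 0.25 M |
| partner | 0.375 M | 0.375 M (fed, over 30 h) | 0.375 M |
| time | 40 h | 40 h | 40 h |
| remark | all else is in the flask from the start; the feed brings no volume worth counting | all else is in the flask from the start; the feed brings no volume worth counting | everything together at the start |

- amounts and yields of target count idle adduct too
- two of one species on the left: rate k times its square, two consumed each time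
- run time (autumn): 40 h

- the flask with the highest share of target in target plus side product ("all alike" if they lie within 1.5 percentage points) (autumn / dawn / dusk / all alike)
- share of target in target plus side product at the end, autumn
- share of target in target plus side product at the end, dawn
- share of target in target plus side product at the end, dusk

I first asked how the two routes divide starting material. Both forward rates carry c(starting material), so their ratio depends on c(partner) and the constants. The crossover level c*, the rate constant of the target step divided by that of the side step, is 1.00 M. At c* the routes tie, and the forward share of target, an instantaneous selectivity, is c*/(c* + c(partner)). At the charged 0.375 M, below c*, that share is 72.7%.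

Did this share last? In dusk, the forward half-life of the target step, with partner as charged, is 12 h, so the 40 h run is longer and the way back must count, whereas the side step has none. I therefore took 72.7% as the forward share at the start of dusk, not as an end value.

Which feed lowers c(partner)? In dawn, before any loss, partner averages half its charge during the feed, or 0.188 M, and at that level the forward share is 84.2%, above the 72.7% at the charged level. Autumn starts with partner at its full charge. I committed to dawn, with forward shares rather than end values.

The forecast also named dawn, with 54% for autumn, 61% for dawn and 47% for dusk: “Feeding partner slowly keeps its level low and gives the least side product”.

The simulation gave dawn the highest share, 63.9%, against 55.9% in autumn and 47.5% in dusk, and the forecast held within tolerance. Over the first 30 h, mean partner was 0.140 M in dawn and 0.244 M in dusk. Put through c*, those means give forward shares of 87.7% for dawn and 80.4% for dusk, in the same order as the end shares and above them.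

A neighbour of dawn, charged with 1.5 M of partner, lies above c*, so the carried share at its charge is 40.0%, with the side route ahead. The computed share there was 39.8%.

(The numbers of this flask are assumed; the result is computed.)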